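42 percentage points of the solid substrate went in 7.33 h of the north-west run. That fall, nearly straight within the scatter, is what to watch, so we read from it the clearing time τ = 17.5 h, the time a whole charge of solid takes to vanish at this constant, zero-order pace.

| flask | solid substrate | remark | time |
|---|---|---|---|
| north-west | 2 M | the very flask that is asked about, followed so far |  |
| flask | 2.0 M |  | 15 h |

north-west run (percent of the solid substrate charged)

| time / h | solid substrate / % | target / % |
|---|---|---|
| 0.667 | 97 | 0 |
| 1.00 | 94 | 3 |
| 1.50 | 88 | 0 |
| 2.50 | 85 | 0 |
| 5.00 | 71 | 6 |
| 8.00 | 55 | 7 |

(standard deviation of a reading: 2 percentage points)

1. which holds at 15 h: what has brought the reaction to rest, or that it has not come to rest (for what has run out or reacted, a solid counts together with what of it has only dissolved; other conformer counts as not reacted) (it is still moving / forward and back rates have come level / all of the solid substrate has reacted)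
2. part of the solid substrate that has turned into other species by 15 h (what has only dissolved and other conformer do not count)
3. amount of target at 15 h, in percent of the solid substrate charged

- given per volume of solution although it is solid: solid substrate
- at the start none of the solid substrate is in solution
- in a conversion other conformer counts as not yet reacted; third conformer counts as reacted
- what has only dissolved of solid substrate counts as not reacted
- the reaction counts as stopped when no species that holds the solid substrate changes by six tenths of a point or more over the second half of the time

Does the solid last to the asked time? We reckon t/τ = 0.857, and because 15 h is shorter than τ, we expect the flask to be still moving. Putting this answer back, the straight line assumed solid present, and by this reckoning solid is still present at the asked time, so we keep the line, which puts the solid substrate left in the flask at 14.1 % of the charge. We therefore put the conversion below 85.9 %, since what has only dissolved does not count as reacted. How much is target? The north-west reading at 8.00 h gives a share s = 15.6 % of the solid lost, hence our 13.4 %, a figure carrying the scatter of a single reading.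

The forecast gives it is still moving, 80 % converted and 12.5 % target, the target a little lower than ours: “Nothing suggests a plateau, so the reaction is most likely still moving”.

The flask gives it is still moving, 77.4 % and 13.2 %, and the forecast held.

    starting material ⇌ other conformer (K = 1.50, k = 0.0418 /min)
    starting material → target (k = 0.00431 /min)
    other conformer → isomer of the product (k = 0.0184 /min)
    other conformer ⇌ third conformer (K = 0.360, k = 0.00579 /min)
    third conformer → third product (k = 0.0327 /min)
    starting material + target → side product (k = 0.00304 /M/min)
    solid substrate ⇌ starting material, rate k7*(cs7 - [starting material]) while solid is left; crystals form when [starting material] > cs7 (solubility = 1.40 M, k = 0.00142 /min)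

In the flask, the solid substrate went on going into solution, standing at 57.5 % after 7.50 h and 15.4 % after 15.0 h, while starting material stood at 4.03 % and then 3.97 %, made and used, each step taken net, at a ratio of 0.998 at 15.0 h, a steady state. Meanwhile the isomer of the product grew from 23.0 % to 50.6 %. The solid left in the flask at 15 h is 2.69 h of clearing at the pace of τ.

For the neighbour flask read at 25 h, τ is shorter, so by τ the solid should have cleared 7.50 h before the reading, and that neighbour shows solid substrate 0 %, conversion >99.9 % and target 16.2 %.

The earlier runs and the new flask were computed on assumed constants.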